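**Plan**

- Germacrane numbering throughout: C1/C10 oxirane, C4 bearing C15, C5 alkene CH, C6 lactone CH–O, C7, C8 CH–OAc, C9, C10 bearing C14, lactone arm C11(=C13)–C12. Retrosynthetic cuts, in order: the two acetate C–O bonds and the C15 oxidation level; the oxirane C–O bonds at C1/C10 and the C14–O bond; C11=C13; the lactone bond O6–C12 and the bond C7–C11; last C6–C7 and C8–C9.
- Enabling feature: C9–C10(C14)=C1–C2–C3–C4(C15)=C5–C6 is the cis,cis head-to-tail isoprene dimer, an eight-membered ring once C6 is bonded to C9. The 1,3-related oxygens on C6 and C8 mark C7–C8 as a ketene unit inserted into that C6–C9 bond.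
- Forward: the commercial eight-membered diene 1 gets its C15 hydroxyl, the C6 ketone and the C6=C9 silyl enol ether. A cyclobutanone is fused on C6–C9 by (2+2) with dichloroketene, and cutting C6–C9 uncovers the ten-membered 1,3-dione. Then follow the acetate arm on C7, the γ-lactone ring on O6, the methylene group, the C14 hydroxyl and the oxirane.
- Stereochemistry: both ring alkene geometries come unchanged from 1. C8, and C7 by dynamic kinetic resolution, come from a Ru–TsDPEN transfer hydrogenation; C6 from an oxazaborolidine (CBS) reduction; the trans lactone follows from C6/C7; C1/C10 from a Sharpless epoxidation directed by the C14 hydroxyl. All earlier stereocentres are racemic and are erased before step 9.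

Key step: step 7

Assumption: commercial 1 is freed from its 1,6-dimethyl isomer before use, and the sense of induction in step 11 follows the usual model (alkenyl arm as the large group for the oxazaborolidine); a Mosher ester analysis of first samples decides whether the enantiomeric catalyst is needed. The Ru–TsDPEN enantiomer in step 9 is chosen so that (7R,8S)-17 is formed, as checked by the same analysis.

Abbreviations: TBDPS = tert-butyldiphenylsilyl, TBS = tert-butyldimethylsilyl.

**Route**

Step 1
Reactants: 1 (1Z,5Z)-1,5-dimethylcycloocta-1,5-diene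
Product: 2 [(1E,5Z)-5-methylcycloocta-1,5-dien-1-yl]methanol (C15 alcohol; both ring alkenes cis within the ring)
Conditions: SeO2 (cat.), t-BuOOH, CH2Cl2, 0 °C to rt, stopped at partial conversion, 1 recycled
Reagents that add atoms: tert-butyl hydroperoxide, CC(C)(C)OO (oxygen source, relayed by selenium dioxide, O=[Se]=O)
Why: SeO2 allylic hydroxylation (ene reaction, then [2,3]-sigmatropic shift) should oxidise the methyl group that lies cis to the vinylic hydrogen, because the ring allylic C–H bonds of the cyclooctadiene are poorly aligned with the π bond, and the ring-cis geometry is the one this shift regenerates.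

Step 2
Reactants: 2 C15 allylic alcohol
Product: 3 rac-cis-(5-methyl-9-oxabicyclo[6.1.0]non-4-en-1-yl)methanol (C4–C5 epoxy alcohol)
Conditions: VO(acac)2 (cat.), t-BuOOH, CH2Cl2, 0 °C to rt
Reagents that add atoms: tert-butyl hydroperoxide, CC(C)(C)OO
Why: Hydroxyl-directed vanadium-catalysed epoxidation should oxidise only the alkene that carries the allylic alcohol (as with geraniol) and leave the more electron-rich C1=C10 alkene; the cis epoxide is racemic and its centres are erased in step 5.

Step 3
Reactants: 3 epoxy alcohol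
Product: 4 rac-tert-butyl[(5-methyl-9-oxabicyclo[6.1.0]non-4-en-1-yl)methoxy]diphenylsilane (TBDPS ether of 3)
Conditions: t-BuPh2SiCl, imidazole, DMF, rt
Reagents that add atoms: tert-butyl(chloro)diphenylsilane, CC(C)(C)[Si](Cl)(c1ccccc1)c1ccccc1
Why: Standard silylation of a primary alcohol; the TBDPS ether is chosen because it should survive acetic acid (step 7), weak acids, lithium amides and the oxidants used up to step 15.

Step 4
Reactants: 4 epoxy silyl ether
Product: 7 rac-1-{[(tert-butyldiphenylsilyl)oxy]methyl}-5-methylcycloocta-2,5-dien-1-ol, via hydroxy selenide 5 (not isolated), via selenoxide 6 (not isolated)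
Conditions: PhSeSePh, NaBH4, EtOH, reflux; then 30% H2O2, pyridine, THF, 0 °C to rt
Reagents that add atoms: none
Why: Selenolate opening of the epoxide (SN2 at the secondary carbon C5, trans) followed by selenoxide syn-elimination, which can only run towards C6 because C4 has no hydrogen, should give the tertiary allylic alcohol with a cis C5=C6 bond.

Step 5
Reactants: 7 tertiary allylic alcohol
Product: 8 (2E,6Z)-3-{[(tert-butyldiphenylsilyl)oxy]methyl}-7-methylcycloocta-2,6-dien-1-one (C6 ketone, C4=C5 enone, C1=C10 alkene; both ring-cis)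
Conditions: pyridinium chlorochromate [C5H5NH][CrO3Cl], Celite, CH2Cl2, rt
Reagents that add atoms: none
Why: Babler–Dauben oxidative transposition: the tertiary allylic chromate ester shifts [3,3] to C6 and is oxidised there, so the oxygen of 7 becomes the C6 carbonyl and the alkene returns to C4=C5, held cis by the ring.

Step 6
Reactants: 8 dienone
Product: 9 tert-butyl{[5-methyl-3-(trimethylsilyloxy)cycloocta-1,3,5-trien-1-yl]methoxy}diphenylsilane (C6–OSiMe3, C6=C9; all three ring double bonds cis)
Conditions: LiN(iPr)2, Me3SiCl (in situ quench), THF, −78 °C; non-aqueous work-up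
Reagents that add atoms: chlorotrimethylsilane, C[Si](C)(C)Cl
Why: Kinetic enolisation of an enone takes the α′ proton, here at C9, the only α′ carbon and also allylic, and in situ silylation should trap the cross-conjugated enolate as the C6=C9 silyl enol ether before the trienol ether can equilibrate or electrocyclise.

Step 7
Reactants: 9 silyl trienol ether; 10 dichloroacetyl chloride
Product: 14 (4E,8Z)-5-{[(tert-butyldiphenylsilyl)oxy]methyl}-9-methylcyclodeca-4,8-diene-1,3-dione, via dichloroketene 11 (not isolated), via dichlorocyclobutanone adduct 12 (not isolated), via dechlorinated cyclobutanone 13 (not isolated)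
Conditions: 10 (slow addition), Et3N, hexane, 0 °C to rt; filter, concentrate; then Zn, AcOH/H2O, rt
Reagents that add atoms: none
Why: Et3N dehydrochlorinates 10 to dichloroketene 11, whose carbonyl carbon (the future C8) is attacked by C9 of the silyl enol ether; the 1,4-zwitterion (chloroenolate at C7, cation at C6 stabilised by the siloxy group and the C4=C5 vinyl group) collapses by C7–C6 bond formation, a stepwise (2+2) cycloaddition that closes the four-membered ring as the cis-fused cyclobutanone 12. The closest known reaction is the cycloaddition of dichloroketene to cyclic silyl enol ethers and the two-carbon ring expansion of the adducts to cycloalkane-1,3-diones. Zinc in acetic acid removes both chlorines first, so that on loss of the silyl group the C6 alkoxide cuts the fusion bond C6–C9 (retro-aldol) and not C6–C7: the carbanion left at C9 is an allylically stabilised enolate of the C8 ketone, whereas cleavage towards C7 would leave an unstabilised primary enolate carbon. No ring is closed in this second event; the ten-membered ring is uncovered from the bicycle, and the two ring-fusion stereocentres of 12 (cis by suprafacial collapse) disappear, so 14 is achiral. The selectivity needed is bonding at C9 and not at the vinylogous terminus C1 or across C10=C1: C9 carries the oxygen-conjugated electron density, attack there leaves the doubly stabilised cation at C6, and amine-generated dichloroketene does not add to unactivated trisubstituted alkenes. Both cis trisubstituted alkenes and the C15 silyl ether are spectators.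

Step 8
Reactants: 14 ten-membered 1,3-dione; 15 tert-butyl bromoacetate
Product: 16 tert-butyl 2-[(4E,8Z)-5-{[(tert-butyldiphenylsilyl)oxy]methyl}-9-methyl-1,3-dioxocyclodeca-4,8-dien-2-yl]acetate (acetate arm on C7; C7 configurationally labile)
Conditions: K2CO3, acetone, rt
Reagents that add atoms: none
Why: C-alkylation of a β-diketone at its most acidic carbon (C7, between the two carbonyls) with a reactive α-bromo ester; the tert-butyl ester is chosen so that the arm cannot lactonise before step 11.

Step 9
Reactants: 16 2-alkyl-1,3-dione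
Product: 17 tert-butyl (7R,8S)-8-hydroxy-6-oxo ester (as 16 with the C8 ketone reduced; C7 arm and C8 hydroxyl trans across the ring, as in the target)
Conditions: RuCl(TsDPEN)(p-cymene) (cat., enantiomer chosen for the (8S)-alcohol), HCO2H/Et3N (5:2), CH2Cl2, rt
Reagents that add atoms: none
Why: Noyori–Ikariya asymmetric transfer hydrogenation with dynamic kinetic resolution, as established for 2-alkyl-1,3-diketones: the non-conjugated, less hindered C8 carbonyl should be reduced in preference to the enone carbonyl, C7 epimerises through the enol faster than hydride transfer, and the chiral ruthenium hydride sets C8 and with it the syn-aldol-type (ring-trans) C7/C8 relationship.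

Step 10
Reactants: 17 β-hydroxy ketone
Product: 18 tert-butyl (7R,8S)-8-(tert-butyldimethylsilyloxy)-6-oxo ester (TBS ether of 17)
Conditions: t-BuMe2SiOTf, 2,6-lutidine, CH2Cl2, −78 °C
Reagents that add atoms: tert-butyldimethylsilyl trifluoromethanesulfonate, CC(C)(C)[Si](C)(C)OS(=O)(=O)C(F)(F)F
Why: Silyl triflate/lutidine silylation protects the aldol-type alcohol without base-induced retro-aldol or epimerisation at C7, and masks O8 so that only O6 can later lactonise and so that the lactone can be enolised.

Step 11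
Reactants: 18 β-silyloxy enone
Product: 20 trans-fused γ-lactone (6R,7S,8S) with C12 on O6 bearing C8–OTBS and C15–OTBDPS, via hydroxy ester 19 (not isolated)
Conditions: (R)-2-methyl-CBS-oxazaborolidine, catecholborane, toluene, −78 °C; MeOH quench; then camphorsulfonic acid (cat.), CH2Cl2, rt
Reagents that add atoms: none
Why: Corey–Bakshi–Shibata reduction of the enone carbonyl, with the alkenyl arm in the large-group site as for alkenyl/sec-alkyl ketones, should deliver hydride to the face that gives the (6R)-alcohol while catecholborane at −78 °C leaves the alkenes untouched; acid-catalysed intramolecular transesterification (5-exo-trig) then closes the lactone on O6, the only free hydroxyl, trans-fused as fixed by C6 and C7.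

Step 12
Reactants: 20 γ-lactone; 21 N,N-dimethylmethyleneiminium iodide (Eschenmoser's salt)
Product: 22 α-(dimethylaminomethyl) lactone (as 20 with CH2NMe2 on C11; C11 as a mixture)
Conditions: LiN(iPr)2, THF, −78 °C; then 21, −78 to 0 °C
Reagents that add atoms: none
Why: Mannich reaction of the lactone lithium enolate with Eschenmoser's salt introduces C13; no other acidic hydrogen or electrophilic carbonyl is present, and the new C11 centre is removed in the next step.

Step 13
Reactants: 22 Mannich base
Product: 24 α-methylene lactone (6R,7S,8S) bearing C8–OTBS and C15–OTBDPS, via ammonium iodide 23 (not isolated)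
Conditions: MeI, MeOH, rt; then NaHCO3, H2O/CH2Cl2, rt
Reagents that add atoms: none
Why: Quaternisation followed by Hofmann-type β-elimination (E1cB through the lactone enolate) should give the exocyclic C11=C13 bond under conditions too mild to disturb the silyl ethers.

Step 14
Reactants: 24 α-methylene lactone
Product: 25 C14 allylic alcohol (as 24 with CH2OH on C10; C1=C10 still ring-cis)
Conditions: SeO2 (cat.), t-BuOOH, CH2Cl2, rt
Reagents that add atoms: tert-butyl hydroperoxide, CC(C)(C)OO (oxygen source, relayed by selenium dioxide, O=[Se]=O)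
Why: SeO2 allylic hydroxylation, known for the 1(10)-alkene of germacranolides that carry an α-methylene lactone, should attack C1=C10, the only alkene without allylic oxygen (C4=C5 is flanked by O6 and O15), at C14, the methyl cis to H1, with the ring-cis geometry retained.

Step 15
Reactants: 25 allylic alcohol
Product: 26 (1R,10R)-epoxy alcohol (oxirane on C1/C10, free C14 hydroxyl; otherwise as 25)
Conditions: Ti(OiPr)4, D-(−)-diethyl tartrate, t-BuOOH, 4 Å molecular sieves, CH2Cl2, −20 °C
Reagents that add atoms: tert-butyl hydroperoxide, CC(C)(C)OO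
Why: Sharpless asymmetric epoxidation of a 2,3-disubstituted allylic alcohol: with the hydroxymethyl group drawn at the lower right, D-(−)-tartrate delivers oxygen to the upper face, which is the (1R,10R) oxirane, and only C1=C10 has a free allylic hydroxyl.

Step 16
Reactants: 26 bis-silyl epoxy alcohol
Product: 27 (1R,6R,7R,8S,10R)-8,14,15-triol (both silyl ethers removed)
Conditions: Bu4NF, AcOH, THF, 0 °C to rt
Reagents that add atoms: none
Why: Fluoride desilylation buffered with acetic acid should free O8 and O15 while keeping the medium non-basic, so that the C8 alkoxide cannot translactonise or add to the methylene lactone and the oxirane is not opened.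

Step 17
Reactants: 27 triol
Product: 28 (1R,6R,7R,8S,10R)-15-oxo-8,14-diol (C15 enal)
Conditions: MnO2 (activated, excess), CH2Cl2, rt
Reagents that add atoms: none
Why: MnO2 oxidises allylic alcohols selectively, and C15 is the only allylic hydroxyl (C14 is now on an oxirane carbon and C8 is a saturated secondary alcohol).

Step 18
Reactants: 28 enal diol
Product: 29 CNP0211286.1, (1R,6R,7R,8S,10R)-8,14-diacetoxy-1,10-epoxy-15-oxo-germacra-4,11(13)-dien-12,6-olide
Conditions: Ac2O, pyridine, 4-(dimethylamino)pyridine (cat.), CH2Cl2, 0 °C to rt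
Reagents that add atoms: acetic anhydride, CC(=O)OC(C)=O
Why: Nucleophile-catalysed acetylation of the two remaining hydroxyls (C8 secondary, C14 primary) should be compatible with the enal, oxirane and methylene lactone and gives the target.

**Compound list**

1 | (1Z,5Z)-1,5-dimethylcycloocta-1,5-diene | C/C1=C/CC/C(C)=C\CC1 | starting material
2 | [(1E,5Z)-5-methylcycloocta-1,5-dien-1-yl]methanol | OC/C1=C/CC/C(C)=C\CC1 | intermediate
3 | rac-cis-(5-methyl-9-oxabicyclo[6.1.0]non-4-en-1-yl)methanol | OC[C@]1(O2)CC/C=C(C)\CC[C@H]12 | intermediate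
4 | rac-cis-tert-butyl[(5-methyl-9-oxabicyclo[6.1.0]non-4-en-1-yl)methoxy]diphenylsilane | CC(C)(C)[Si](c3ccccc3)(c4ccccc4)OC[C@]1(O2)CC/C=C(C)\CC[C@H]12 | intermediate
5 | rac-trans-1-{[(tert-butyldiphenylsilyl)oxy]methyl}-5-methyl-2-(phenylselanyl)cyclooct-5-en-1-ol | CC(C)(C)[Si](c3ccccc3)(c4ccccc4)OC[C@]1(O)CC/C=C(C)\CC[C@@H]1[Se]c5ccccc5 | intermediate
6 | selenoxide of 5 (mixture at selenium) | CC(C)(C)[Si](c3ccccc3)(c4ccccc4)OC[C@]1(O)CC/C=C(C)\CC[C@@H]1[Se](=O)c5ccccc5 | intermediate
7 | rac-(2Z,5Z)-1-{[(tert-butyldiphenylsilyl)oxy]methyl}-5-methylcycloocta-2,5-dien-1-ol | CC(C)(C)[Si](c3ccccc3)(c4ccccc4)OCC1(O)/C=C\C/C(C)=C\CC1 | intermediate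
8 | (2E,6Z)-3-{[(tert-butyldiphenylsilyl)oxy]methyl}-7-methylcycloocta-2,6-dien-1-one | O=C1/C=C(CO[Si](c3ccccc3)(c4ccccc4)C(C)(C)C)\CC/C=C(C)\C1 | intermediate
9 | tert-butyl{[5-methyl-3-(trimethylsilyloxy)cycloocta-1,3,5-trien-1-yl]methoxy}diphenylsilane (all ring double bonds cis) | C1/C(CO[Si](c3ccccc3)(c4ccccc4)C(C)(C)C)=C\C(O[Si](C)(C)C)=C/C(C)=C\C1 | intermediate
10 | dichloroacetyl chloride | ClC(Cl)C(Cl)=O | starting material
11 | dichloroketene | ClC(Cl)=C=O | intermediate
12 | rac-cis-fused 10,10-dichloro-3-{[(tert-butyldiphenylsilyl)oxy]methyl}-7-methyl-1-(trimethylsilyloxy)bicyclo[6.2.0]deca-2,6-dien-9-one | C[Si](C)(C)O[C@@]12/C=C(CO[Si](c3ccccc3)(c4ccccc4)C(C)(C)C)\CC/C=C(C)\[C@@H]1C(=O)C2(Cl)Cl | intermediate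
13 | rac-cis-fused 3-{[(tert-butyldiphenylsilyl)oxy]methyl}-7-methyl-1-(trimethylsilyloxy)bicyclo[6.2.0]deca-2,6-dien-9-one | C[Si](C)(C)O[C@@]12/C=C(CO[Si](c3ccccc3)(c4ccccc4)C(C)(C)C)\CC/C=C(C)\[C@@H]1C(=O)C2 | intermediate
14 | (4E,8Z)-5-{[(tert-butyldiphenylsilyl)oxy]methyl}-9-methylcyclodeca-4,8-diene-1,3-dione (ketones at C6 and C8; both ring alkenes cis in the ring) | C1C(=O)C/C(C)=C\CC/C(CO[Si](c3ccccc3)(c4ccccc4)C(C)(C)C)=C\C1=O | intermediate
15 | tert-butyl bromoacetate | CC(C)(C)OC(=O)CBr | starting material
16 | tert-butyl 2-[(4E,8Z)-5-{[(tert-butyldiphenylsilyl)oxy]methyl}-9-methyl-1,3-dioxocyclodeca-4,8-dien-2-yl]acetate (C7 labile) | CC(C)(C)OC(=O)CC1C(=O)C/C(C)=C\CC/C(CO[Si](c3ccccc3)(c4ccccc4)C(C)(C)C)=C\C1=O | intermediate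
17 | tert-butyl ester of the (7R,8S)-8-hydroxy-6-oxo acid (16 with C8 reduced; C7 arm trans to O8) | CC(C)(C)OC(=O)C[C@@H]1[C@@H](O)C/C(C)=C\CC/C(CO[Si](c3ccccc3)(c4ccccc4)C(C)(C)C)=C\C1=O | intermediate
18 | C8 TBS ether of 17 (7R,8S) | CC(C)(C)OC(=O)C[C@@H]1[C@@H](O[Si](C)(C)C(C)(C)C)C/C(C)=C\CC/C(CO[Si](c3ccccc3)(c4ccccc4)C(C)(C)C)=C\C1=O | intermediate
19 | (6R,7S,8S)-6-hydroxy tert-butyl ester (18 with C6 reduced) | CC(C)(C)OC(=O)C[C@@H]1[C@@H](O[Si](C)(C)C(C)(C)C)C/C(C)=C\CC/C(CO[Si](c3ccccc3)(c4ccccc4)C(C)(C)C)=C\[C@H]1O | intermediate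
20 | (6R,7S,8S)-trans-fused γ-lactone (C12 on O6, C11 is CH2), C8–OTBS, C15–OTBDPS, C1=C10 and C4=C5 ring-cis | C1C(=O)O[C@@H]2/C=C(/CO[Si](c3ccccc3)(c4ccccc4)C(C)(C)C)CC/C=C(C)\C[C@H](O[Si](C)(C)C(C)(C)C)[C@@H]12 | intermediate
21 | N,N-dimethylmethyleneiminium iodide | C=[N+](C)C.[I-] | starting material
22 | 20 with CH2NMe2 on C11 (C11 mixture) | CN(C)CC1C(=O)O[C@@H]2/C=C(/CO[Si](c3ccccc3)(c4ccccc4)C(C)(C)C)CC/C=C(C)\C[C@H](O[Si](C)(C)C(C)(C)C)[C@@H]12 | intermediate
23 | trimethylammonium iodide of 22 | C[N+](C)(C)CC1C(=O)O[C@@H]2/C=C(/CO[Si](c3ccccc3)(c4ccccc4)C(C)(C)C)CC/C=C(C)\C[C@H](O[Si](C)(C)C(C)(C)C)[C@@H]12.[I-] | intermediate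
24 | (6R,7S,8S)-α-methylene lactone, C8–OTBS, C15–OTBDPS | C=C1C(=O)O[C@@H]2/C=C(/CO[Si](c3ccccc3)(c4ccccc4)C(C)(C)C)CC/C=C(C)\C[C@H](O[Si](C)(C)C(C)(C)C)[C@@H]12 | intermediate
25 | 24 with C14 hydroxyl (CH2OH on C10) | C=C1C(=O)O[C@@H]2/C=C(/CO[Si](c3ccccc3)(c4ccccc4)C(C)(C)C)CC/C=C(CO)\C[C@H](O[Si](C)(C)C(C)(C)C)[C@@H]12 | intermediate
26 | (1R,6R,7S,8S,10R)-1,10-epoxy-14-hydroxy lactone, C8–OTBS, C15–OTBDPS | C=C1C(=O)O[C@@H]2/C=C(/CO[Si](c4ccccc4)(c5ccccc5)C(C)(C)C)CC[C@H]3O[C@@]3(CO)C[C@H](O[Si](C)(C)C(C)(C)C)[C@@H]12 | intermediate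
27 | (1R,6R,7R,8S,10R)-1,10-epoxy-8,14,15-trihydroxy lactone | C=C1C(=O)O[C@@H]2/C=C(/CO)CC[C@H]3O[C@@]3(CO)C[C@H](O)[C@@H]12 | intermediate
28 | (1R,6R,7R,8S,10R)-1,10-epoxy-8,14-dihydroxy-15-oxo lactone | C=C1C(=O)O[C@@H]2/C=C(/C=O)CC[C@H]3O[C@@]3(CO)C[C@H](O)[C@@H]12 | intermediate
29 | CNP0211286.1, (1R,6R,7R,8S,10R)-8,14-diacetoxy-1,10-epoxy-15-oxo lactone | C=C1C(=O)O[C@@H]2/C=C(/C=O)CC[C@H]3O[C@@]3(COC(C)=O)C[C@H](OC(C)=O)[C@@H]12 | target

**Step count and risks**

Total: 18 steps. Longest linear sequence: 18 steps from 1 (the route is fully linear; 10, 15 and 21 enter as purchased reagents).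

Steps most likely to fail:

Step 7. The ketene may bond at the vinylogous terminus C1 of the C6=C9–C10=C1 dienol ether, or across C10=C1, in competition with C9, and silyl transfer within the zwitterion may give open-chain C-acylation without ring expansion. The fallback takes the C10=C1 alkene out of conjugation before the cycloaddition. It sets out from 8: OsO4 (cat.) with N-methylmorpholine N-oxide should dihydroxylate the electron-rich C1=C10 alkene, not the enone alkene, to the cis-diol F1; 2,2-dimethoxypropane with pyridinium p-toluenesulfonate gives the acetonide F2; LiN(iPr)2/Me3SiCl gives the silyl dienol ether F3, in which C9 is the only nucleophilic carbon. Compound 10 with Et3N and then Zn/AcOH, as in step 7, should lead through the dichlorocyclobutanone F4 and the cyclobutanone F5 to the dione acetonide F6. Aqueous acetic acid frees the dione diol F7, thiocarbonyldiimidazole gives the cyclic thiocarbonate F8, and a Corey–Winter olefination under the mild Corey–Hopkins conditions (1,3-dimethyl-2-phenyl-1,3,2-diazaphospholidine, 40 °C, below the temperature at which the 1,5-diene could undergo Cope rearrangement) restores the cis C1=C10 alkene. The route is rejoined at 14.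

Step 9. Hydride transfer may fail to discriminate the two carbonyls of the 2-alkyl dione, or the dynamic kinetic resolution may give an unfavourable ratio at the labile C7 centre. The fallback reduces before alkylating, so that C7 is set by substrate-controlled enolate alkylation. It sets out from 14: the appropriate enantiomer of the same ruthenium catalyst with HCO2H/Et3N should reduce the unsubstituted 1,3-dione at its non-conjugated C8 carbonyl to the (8S)-hydroxy enone F9; t-BuMe2SiOTf/2,6-lutidine gives the silyl ether F10; LiN(iPr)2 at −78 °C forms the only possible α′-enolate (C7), which is alkylated with 15 on the face away from the neighbouring silyloxy group. The route is rejoined at 18.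

Step 11. Hydride may be delivered to the wrong face of the C6 carbonyl, because the branched C7 arm competes with the alkenyl arm for the large-group site of the oxazaborolidine and the facial bias of the ten-membered ring is unknown. The fallback corrects C6 by inversion. It sets out from 18: if the reduction (with the oxazaborolidine or with NaBH4/CeCl3) gives mainly the C6 epimer, the (6S)-hydroxy ester F11, a Mitsunobu reaction with 4-nitrobenzoic acid (PPh3, diisopropyl azodicarboxylate) inverts C6 to the (6R)-4-nitrobenzoate F12; K2CO3 in MeOH removes the ester to give 19, which is lactonised with camphorsulfonic acid as in step 11. The route is rejoined at 20.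

**Further compounds**

F1 | step 7 | rac-cis-1,10-diol of 8 (6,7-dihydroxy-3-{[(tert-butyldiphenylsilyl)oxy]methyl}-7-methylcyclooct-2-en-1-one) | O=C1/C=C(CO[Si](c3ccccc3)(c4ccccc4)C(C)(C)C)\CC[C@H](O)[C@](C)(O)C1
F2 | step 7 | acetonide of F1 | O=C1/C=C(CO[Si](c3ccccc3)(c4ccccc4)C(C)(C)C)\CC[C@@H]2OC(C)(C)O[C@]2(C)C1
F3 | step 7 | C6=C9 trimethylsilyl dienol ether of F2 | C1/C(CO[Si](c3ccccc3)(c4ccccc4)C(C)(C)C)=C\C(O[Si](C)(C)C)=C/[C@@]2(C)OC(C)(C)O[C@H]2C1
F4 | step 7 | dichlorocyclobutanone adduct of F3 (cis ring fusion, mixture relative to the acetonide) | C[Si](C)(C)OC12/C=C(CO[Si](c4ccccc4)(c5ccccc5)C(C)(C)C)\CC[C@@H]3OC(C)(C)O[C@]3(C)C1C(=O)C2(Cl)Cl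
F5 | step 7 | dechlorinated cyclobutanone from F4 | C[Si](C)(C)OC12/C=C(CO[Si](c4ccccc4)(c5ccccc5)C(C)(C)C)\CC[C@@H]3OC(C)(C)O[C@]3(C)C1C(=O)C2
F6 | step 7 | 1,10-acetonide of the ten-membered 1,3-dione | C1C(=O)C[C@@]2(C)OC(C)(C)O[C@H]2CC/C(CO[Si](c3ccccc3)(c4ccccc4)C(C)(C)C)=C\C1=O
F7 | step 7 | cis-1,10-diol of the ten-membered 1,3-dione | C1C(=O)C[C@@](C)(O)[C@@H](O)CC/C(CO[Si](c3ccccc3)(c4ccccc4)C(C)(C)C)=C\C1=O
F8 | step 7 | cyclic 1,10-thiocarbonate of F7 | C1C(=O)C[C@@]2(C)OC(=S)O[C@H]2CC/C(CO[Si](c3ccccc3)(c4ccccc4)C(C)(C)C)=C\C1=O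
F9 | step 9 | (8S)-8-hydroxy-6-oxo enone (14 with C8 reduced) | C1[C@@H](O)C/C(C)=C\CC/C(CO[Si](c3ccccc3)(c4ccccc4)C(C)(C)C)=C\C1=O
F10 | step 9 | C8 TBS ether of F9 | C1[C@@H](O[Si](C)(C)C(C)(C)C)C/C(C)=C\CC/C(CO[Si](c3ccccc3)(c4ccccc4)C(C)(C)C)=C\C1=O
F11 | step 11 | (6S)-hydroxy tert-butyl ester, C6 epimer of 19 | CC(C)(C)OC(=O)C[C@@H]1[C@@H](O[Si](C)(C)C(C)(C)C)C/C(C)=C\CC/C(CO[Si](c3ccccc3)(c4ccccc4)C(C)(C)C)=C\[C@@H]1O
F12 | step 11 | (6R)-4-nitrobenzoate of 19 | CC(C)(C)OC(=O)C[C@@H]1[C@@H](O[Si](C)(C)C(C)(C)C)C/C(C)=C\CC/C(CO[Si](c3ccccc3)(c4ccccc4)C(C)(C)C)=C\[C@H]1OC(=O)c5ccc(cc5)[N+](=O)[O-]
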